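The side chain is cut between benzylic C1′ and C2′. Both carbons are innately electrophilic. C1′, flanked by O-2 and O-4 of the phloroglucinol ring, is a quinone-methide carbon. C2′ is the CH2 terminus of an oxirane built on carbinol carbon C3′. A phenylsulfonyl group, introduced through that quinone methide, reverses the polarity of C1′. In the key step the lithiated, tris-silylated benzylic sulfone opens (S)-2-methyl-2-(4-methylpent-3-enyl)oxirane at CH2. This joins both halves in one operation and leaves the C3′ stereocentre untouched. Fluoride then frees the phenols, sulfinate departs through a second quinone methide, and borohydride completes the C1′ methylene.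

Key step: step 5

Numbering used: ring C1 bears the isobutyryl group, C3 the side chain and C5 the ring hydrogen; the side chain runs from C1′ (benzylic) to C8′.
Assumption: in step 4 the BINOL antipode of the catalyst is the one whose sense of induction gives the S epoxide; both antipodes are commercial.

Step 1
Reactants: 1 phloroglucinol (benzene-1,3,5-triol); 2 isobutyryl chloride (2-methylpropanoyl chloride)
Product: 3 phlorisobutyrophenone [2-methyl-1-(2,4,6-trihydroxyphenyl)propan-1-one]
Conditions: AlCl3 (3.5 equiv), CH2Cl2/MeNO2, 0 to 40 °C; then ice/1 M HCl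
Reagents that add atoms: none
Why: Friedel–Crafts acylation of the C3-symmetric, very electron-rich arene has no regiochemical issue and should stop after one acylation, because the chelated aryl ketone deactivates the ring.

Step 2
Reactants: 3 phlorisobutyrophenone
Product: 5 2-methyl-1-{2,4,6-trihydroxy-3-[(phenylsulfonyl)methyl]phenyl}propan-1-one, via ortho-quinone methide 4 (not isolated)
Conditions: PhSO2Na (2 equiv), 37% aq. CH2O (1.0 equiv, slow addition), HCO2H/H2O, rt
Reagents that add atoms: formaldehyde C=O; sodium benzenesulfinate [Na+].[O-]S(=O)c1ccccc1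
Why: In this Mannich-type three-component sulfonylmethylation, hydroxymethylation at one of the two equivalent free ring carbons and loss of water give quinone methide 4, which the soft sulfinate sulfur, present in excess, should capture by conjugate addition with rearomatisation faster than a second molecule of 3 can.

Step 3
Reactants: 5 triphenol sulfone
Product: 6 1-{2,4,6-tris[(tert-butyldimethylsilyl)oxy]-3-[(phenylsulfonyl)methyl]phenyl}-2-methylpropan-1-one
Conditions: TBSOTf (3.6 equiv), 2,6-lutidine (5 equiv), CH2Cl2, −78 to 0 °C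
Reagents that add atoms: tert-butyldimethylsilyl triflate CC(C)(C)[Si](C)(C)OS(=O)(=O)C(F)(F)F
Why: O-Silylation with a silyl triflate and a weak hindered base is fast even for the chelated phenols, so phenoxide-driven loss of sulfinate gets no time, and the three ethers remove every acidic O–H and close the quinone-methide exit for the carbanion step.

Step 4
Reactants: 7 6-methylhept-5-en-2-one
Product: 8 (S)-2-methyl-2-(4-methylpent-3-en-1-yl)oxirane
Conditions: dimethyloxosulfonium methylide (from Me3S(O)I, NaH, THF); La–Li3–tris(binaphthoxide) (5 mol %), [2,4,6-(MeO)3C6H2]3P=O (5 mol %), MS 5 Å, THF, rt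
Reagents that add atoms: trimethylsulfoxonium iodide C[S+](C)(C)=O.[I-]
Why: In this catalytic asymmetric Corey–Chaykovsky epoxidation the heterobimetallic binaphthoxide binds ketone and ylide together and tells methyl from the primary alkyl chain, so methylene transfer to one carbonyl face sets the only stereocentre of the target as S, while the unactivated trisubstituted alkene is inert to the ylide.

Step 5
Reactants: 6 tris-silylated benzylic sulfone; 8 (S)-oxirane
Product: 10 1-{2,4,6-tris[(tert-butyldimethylsilyl)oxy]-3-[(3S)-3-hydroxy-3,7-dimethyl-1-(phenylsulfonyl)oct-6-en-1-yl]phenyl}-2-methylpropan-1-one (both C1′ epimers), via lithiated sulfone 9 (not isolated)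
Conditions: n-BuLi (1.05 equiv), THF, −78 °C; then 8 (1.5 equiv), BF3·OEt2 (1.5 equiv), −78 °C; sat. aq. NaHCO3 at −78 °C
Reagents that add atoms: none
Why: n-BuLi removes a benzylic proton of 6, which is kinetically and thermodynamically more acidic than the hindered tertiary α-CH of the twisted ketone, and α-sulfonyl carbanion 9 attacks the BF3-bound oxirane at its CH2 carbon in an SN2 process that forms the C1′–C2′ bond. The closest known reaction type is the Lewis-acid-assisted opening of 2,2-disubstituted terminal epoxides by lithiated sulfones. No ring is closed; the three-membered ring is opened by cleavage of the CH2–O bond only. C3′ is not touched, so its S configuration is carried over from 8, whereas the new sulfonyl-bearing C1′ centre forms without control, which is harmless because both epimers converge on one CH2 group in step 6. Regioselectivity (CH2 against the quaternary carbon) rests on the steric bias of the oxirane and on the low temperature that suppresses ionisation and hydride shift; chemoselectivity rests on the di-ortho-substituted ketone, which resists addition, and on the borate-capped alkoxide, which cannot attack the neighbouring silyl ethers. The two-electron pathway with the charge on C1′ also avoids a C2′ radical, which would cyclise 5-exo onto the C6′=C7′ alkene, and a C2′ carbanion, which would expel the β-oxygen.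

Step 6
Reactants: 10 γ-hydroxy sulfone (both C1′ epimers)
Product: 13 target 1-{2,4,6-trihydroxy-3-[(3S)-3-hydroxy-3,7-dimethyloct-6-en-1-yl]phenyl}-2-methylpropan-1-one, via triphenol sulfone 11 (not isolated), via ortho-quinone methide 12 (not isolated)
Conditions: NaBH4 (6 equiv), THF/i-PrOH 4:1, −20 °C; then TBAF (3.5 equiv, slow addition), −20 to 0 °C; aq. NH4Cl
Reagents that add atoms: none
Why: Fluoride cleaves the three aryl silyl ethers, a phenoxide ortho or para to C1′ expels benzenesulfinate (base-induced quinone-methide generation from a 2-(1-sulfonylalkyl)phenol), and borohydride kept in excess should deliver hydride to C1′ of 12 with rearomatisation faster than tautomerisation or cycloaddition, while the phenoxide-conjugated ketone, the alkene and the C3′ carbinol are not affected.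

Compound list
1 | phloroglucinol (benzene-1,3,5-triol) | Oc1cc(O)cc(O)c1 | starting material
2 | isobutyryl chloride | CC(C)C(=O)Cl | starting material
3 | phlorisobutyrophenone, 2-methyl-1-(2,4,6-trihydroxyphenyl)propan-1-one | CC(C)C(=O)c1c(O)cc(O)cc1O | intermediate
4 | 3,5-dihydroxy-6-methylidene-4-(2-methylpropanoyl)cyclohexa-2,4-dien-1-one (ortho-quinone methide) | C=C1C(=O)C=C(O)C(C(=O)C(C)C)=C1O | intermediate
5 | 2-methyl-1-{2,4,6-trihydroxy-3-[(phenylsulfonyl)methyl]phenyl}propan-1-one | CC(C)C(=O)c1c(O)cc(O)c(CS(=O)(=O)c2ccccc2)c1O | intermediate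
6 | 1-{2,4,6-tris[(tert-butyldimethylsilyl)oxy]-3-[(phenylsulfonyl)methyl]phenyl}-2-methylpropan-1-one | CC(C)C(=O)c1c(O[Si](C)(C)C(C)(C)C)cc(O[Si](C)(C)C(C)(C)C)c(CS(=O)(=O)c2ccccc2)c1O[Si](C)(C)C(C)(C)C | intermediate
7 | 6-methylhept-5-en-2-one | CC(=O)CCC=C(C)C | starting material
8 | (S)-2-methyl-2-(4-methylpent-3-en-1-yl)oxirane | CC(C)=CCC[C@]1(C)OC1 | intermediate
9 | α-lithio derivative of sulfone 6 | [Li]C(c1c(O[Si](C)(C)C(C)(C)C)cc(O[Si](C)(C)C(C)(C)C)c(C(=O)C(C)C)c1O[Si](C)(C)C(C)(C)C)S(=O)(=O)c1ccccc1 | intermediate
10 | 1-{2,4,6-tris[(tert-butyldimethylsilyl)oxy]-3-[(3S)-3-hydroxy-3,7-dimethyl-1-(phenylsulfonyl)oct-6-en-1-yl]phenyl}-2-methylpropan-1-one, both C1′ epimers | CC(C)=CCC[C@](C)(O)CC(c1c(O[Si](C)(C)C(C)(C)C)cc(O[Si](C)(C)C(C)(C)C)c(C(=O)C(C)C)c1O[Si](C)(C)C(C)(C)C)S(=O)(=O)c1ccccc1 | intermediate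
11 | 1-{2,4,6-trihydroxy-3-[(3S)-3-hydroxy-3,7-dimethyl-1-(phenylsulfonyl)oct-6-en-1-yl]phenyl}-2-methylpropan-1-one (present as phenoxide) | CC(C)=CCC[C@](C)(O)CC(c1c(O)cc(O)c(C(=O)C(C)C)c1O)S(=O)(=O)c1ccccc1 | intermediate
12 | 3,5-dihydroxy-6-[(3S)-3-hydroxy-3,7-dimethyloct-6-en-1-ylidene]-4-(2-methylpropanoyl)cyclohexa-2,4-dien-1-one (ortho-quinone methide) | CC(C)=CCC[C@](C)(O)CC=C1C(=O)C=C(O)C(C(=O)C(C)C)=C1O | intermediate
13 | 1-{2,4,6-trihydroxy-3-[(3S)-3-hydroxy-3,7-dimethyloct-6-en-1-yl]phenyl}-2-methylpropan-1-one | CC(C)=CCC[C@](C)(O)CCc1c(O)cc(O)c(C(=O)C(C)C)c1O | target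

Total step count: 6. Longest linear sequence: 5 (steps 1, 2, 3, 5, 6).

Steps most likely to fail

Step 5.
- What may go wrong: attack of the doubly ortho-flanked carbanion may be slow. Lewis-acid-induced isomerisation of the oxirane (hydride shift) or loss of silyl groups could then overtake C–C bond formation.
- Fallback, from 5 back to 13: Lewis-acid activation and silyl ethers are both given up, and the nucleophile is activated instead.
- Compound 5 is protected with MOMCl/i-Pr2NEt (CH2Cl2, 0 °C) as 1-{2,4,6-tris(methoxymethoxy)-3-[(phenylsulfonyl)methyl]phenyl}-2-methylpropan-1-one F1.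
- Deprotonation with n-BuLi gives a carbanion whose acetal oxygens chelate lithium and which tolerates hours at room temperature. In THF/DMPU (−78 °C to rt) it opens 8 to the tris-MOM γ-hydroxy sulfone F2.
- Electron-transfer desulfonylation (Na/Hg, Na2HPO4, MeOH/THF, −20 °C) gives the tris-MOM ether of the target F3.
- ZnBr2/n-PrSH (CH2Cl2, 0 °C) frees the phenols to give 13 without protic acid.

Step 6.
- What may go wrong: the quinone methide may be diverted before hydride arrives. The routes are intramolecular hetero-Diels–Alder capture by the C6′=C7′ alkene and tautomerisation to the styrene.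
- Fallback, from 10 back to 13: the C–S bond is cleaved by electron transfer while all phenols are still silylated, so no quinone methide can arise.
- Na/Hg with Na2HPO4 in THF/MeOH at −20 °C gives the tris-TBS ether of the target F4.
- TBAF buffered with AcOH (THF, 0 °C) then gives 13.

Step 2.
- What may go wrong: quinone methide 4 may be captured by a second molecule of 3 to form a methylene bridge. The sulfone may re-ionise, or a second substitution may occur at C5.
- Fallback, from 3 back to 6: the trap is changed to a thiol and the sulfur oxidation level is adjusted later.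
- Compound 3, aq. CH2O and PhSH (cat. Et3N, EtOH, reflux) give 2-methyl-1-{2,4,6-trihydroxy-3-[(phenylsulfanyl)methyl]phenyl}propan-1-one F5, whose thioether does not re-ionise.
- Silylation as in step 3 gives the tris-TBS sulfide F6.
- mCPBA (2.2 equiv, NaHCO3, CH2Cl2, 0 °C) oxidises sulfur to give 6. No alkene is present at that stage.

Further compounds
F1 | step 5 | 1-{2,4,6-tris(methoxymethoxy)-3-[(phenylsulfonyl)methyl]phenyl}-2-methylpropan-1-one | CC(C)C(=O)c1c(OCOC)cc(OCOC)c(CS(=O)(=O)c2ccccc2)c1OCOC
F2 | step 5 | 1-{3-[(3S)-3-hydroxy-3,7-dimethyl-1-(phenylsulfonyl)oct-6-en-1-yl]-2,4,6-tris(methoxymethoxy)phenyl}-2-methylpropan-1-one, both C1′ epimers | CC(C)=CCC[C@](C)(O)CC(c1c(OCOC)cc(OCOC)c(C(=O)C(C)C)c1OCOC)S(=O)(=O)c1ccccc1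
F3 | step 5 | 1-{3-[(3S)-3-hydroxy-3,7-dimethyloct-6-en-1-yl]-2,4,6-tris(methoxymethoxy)phenyl}-2-methylpropan-1-one | CC(C)=CCC[C@](C)(O)CCc1c(OCOC)cc(OCOC)c(C(=O)C(C)C)c1OCOC
F4 | step 6 | 1-{2,4,6-tris[(tert-butyldimethylsilyl)oxy]-3-[(3S)-3-hydroxy-3,7-dimethyloct-6-en-1-yl]phenyl}-2-methylpropan-1-one | CC(C)=CCC[C@](C)(O)CCc1c(O[Si](C)(C)C(C)(C)C)cc(O[Si](C)(C)C(C)(C)C)c(C(=O)C(C)C)c1O[Si](C)(C)C(C)(C)C
F5 | step 2 | 2-methyl-1-{2,4,6-trihydroxy-3-[(phenylsulfanyl)methyl]phenyl}propan-1-one | CC(C)C(=O)c1c(O)cc(O)c(CSc2ccccc2)c1O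
F6 | step 2 | 1-{2,4,6-tris[(tert-butyldimethylsilyl)oxy]-3-[(phenylsulfanyl)methyl]phenyl}-2-methylpropan-1-one | CC(C)C(=O)c1c(O[Si](C)(C)C(C)(C)C)cc(O[Si](C)(C)C(C)(C)C)c(CSc2ccccc2)c1O[Si](C)(C)C(C)(C)C
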